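Beta holds 1.50 equiv of activator on its starting material and gamma 0.750, and in both runs the starting material levels off with most of it unreacted.

| flask | starting material | activator | remark | time |
|---|---|---|---|---|
| beta | 0.068 M (in portions, 4) | 0.102 M | the very flask that is asked about, followed so far; portions every 20 min |  |
| gamma | 0.068 M (in portions, 4) | 0.051 M | run made earlier; portions every 20 min |  |
| flask | 0.068 M (in portions, 4) | 0.102 M | the portions of starting material follow each other after 20 min, the first at the start | 15 h |

| run | time / h | starting material / % | ring / % |
|---|---|---|---|
| beta | 1.33 | 78 | 5 |
| beta | 2.50 | 72 | 15 |
| beta | 4.00 | 71 | 14 |
| beta | 5.00 | 68 | 12 |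
| beta | 6.00 | 71 | 15 |
| beta | 8.00 | 66 | 14 |
| gamma | 2.00 | 84 | 6 |
| gamma | 4.00 | 84 | 8 |
| gamma | 5.00 | 84 | 10 |
| gamma | 8.00 | 82 | 9 |
| gamma | 10.0 | 83 | 9 |

(each reading ± 2 percentage points)

- at 15 h, what has stopped the reaction, if anything has (it is still moving / the activator has run out first / all of the starting material has reacted)
- how much of the starting material has reacted by 15 h
- how much ring there is at 15 h, in percent of the starting material charged

- the reaction counts as stopped when no species that holds the starting material changes by six tenths of a point or more over the second half of the time

Averaging the level readings, from 4.00 h on in beta and over the whole of gamma, beta keeps 69.0% of its starting material and gamma 83.4%.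

We open a ledger for the activator in beta, the flask asked about. If each starting material that reacted took one activator, that entry is 0.0211 M of the 0.102 M charged, so the other 0.0809 M, if the level means the activator has gone, must stand under a loss that takes no starting material.

Now we replace the falling [activator] by its mean over its life. If that loss sets the life, [starting material] falls pseudo-first-order, and the logarithm of charged over left grows in proportion to the activator charged. The logarithm in beta is indeed twice that in gamma. So we carry the dose, the activator charge that lowers the remaining starting material by a factor e, which gamma puts at 0.281 M.

The portions are ignored, and that error can be checked. This dose, taken from gamma, leaves 69.6% in beta against the 69.0% read, a gap smaller than the scatter of 2 percentage points. Our reckoning for the flask at 15 h is a conversion of 30.4%, lower than the forecast's 32%.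

The forecast says the activator has run out first, with ring at 14%: “By 15 h the flask should be dead”.

The flask gives the activator has run out first, a conversion of 32.5% and ring at 15.6%; the dose had given 30.4%.

    starting material + activator → activated form (k = 0.0726 L mol⁻¹ min⁻¹)
    starting material + activated form → open dimer (k = 0.113 L mol⁻¹ min⁻¹)
    activated form → ring (k = 0.0159 min⁻¹)
    activator → decomposed reagent (k = 0.0138 min⁻¹)
    starting material + activated form → side product (k = 0.0667 L mol⁻¹ min⁻¹)

By 3.00 h the decomposition of activator, running beside the formation of activated form, had 96% of its turnover behind it, and at 1.00 h activated form stood at 6.52%. By 7.50 h activated form stood at 0.0310%, and at 15 h the books close with 1.26 equiv decomposed and 24.1% of the starting material charge activated, leaving the limiting reagent, activator, at 0% against 68% of starting material.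

With 0.41 M of activator, the dose leaves 23.2% of the starting material. The computed flask leaves 22%.

The readings were computed from invented constants; noise was put on by code.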